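**Plan**

- Locants: ring A = C1–C5 (side chain on C1, methyl on C4, spiro C5); ring B = C5–C10 (C7=C8, methyl on C8, acyloxy on C9); C6′ = side-chain CH(CH3); C5′ = the adjoining =CH of the ylidene lactone.
- Cuts, in retrosynthetic order: the C9–O ester; the C5′=C(lactone) bond (aldol–dehydration); the C5–C1 bond of ring A together with the C6′–H bond (ene reaction); C1=C6′ (olefination); the aryl–C4 bond (conjugate addition).
- Forward: the C4–C1 chain is grown on an aryl group that is ring B in aromatic form. Birch reduction unmasks ring B, ring A then closes at spiro C5, and the butenolide and the 3-phenylpropanoate go on last.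
- Enabling feature: ring B is a latent 2-methylanisole. Its Birch diene offers the C5=C6 alkene next to the doubly allylic C7–H2, and the C4–C3–C2 tether holds the (Z)-enoate C1=C6′ within reach, so one ene reaction creates spiro C5.
- Stereochemistry: C4 from Rh/(R)-BINAP conjugate addition; C5, C1 and C6′ from the ene step (C4-directed face, cis-fused transition state, (Z)-enoate geometry); C9 from a reagent-controlled CBS reduction; the (Z)-ylidene from a thermodynamically controlled E1cB elimination.

Key step: step 8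

Remark: the spirocyclic intermediates are named with the locants defined above; the target as drawn is (1R,4S,5S,9S,6′S) with a (Z)-ylidene lactone.

**Route**

Step 1
Reactants: 1 (3-methoxy-4-methylphenyl)boronic acid; 2 propan-2-yl (2E)-but-2-enoate
Product: 3 propan-2-yl (3S)-3-(3-methoxy-4-methylphenyl)butanoate
Conditions: Rh(acac)(C2H4)2 (3 mol %), (R)-BINAP, 1,4-dioxane/H2O, 100 °C
Reagents that add atoms: none
Why: Hayashi–Miyaura rhodium-catalysed 1,4-addition, in which the aryl-rhodium BINAP species inserts the (E)-enoate on one enantioface and water protonates the resulting oxa-π-allyl; with (R)-BINAP the aryl group should be delivered to the face that gives the (3S) ester, which fixes C4, and the isopropyl ester is chosen because bulkier crotonates react with higher enantioselectivity.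

Step 2
Reactants: 3 propan-2-yl (3S)-3-(3-methoxy-4-methylphenyl)butanoate
Product: 4 (3S)-3-(3-methoxy-4-methylphenyl)butanal
Conditions: i-Bu2AlH (DIBAL-H), CH2Cl2, −78 °C; MeOH, then aq. potassium sodium tartrate
Reagents that add atoms: none
Why: Low-temperature DIBAL-H half-reduction of an ester to the aldehyde, quenched cold to prevent over-reduction; the stereocentre is β to the carbonyl and is not at risk.

Step 3
Reactants: 4 (3S)-3-(3-methoxy-4-methylphenyl)butanal
Product: 5 2-methoxy-1-methyl-4-[(2S)-pent-4-en-2-yl]benzene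
Conditions: Ph3PCH3Br, KOtBu, THF, 0 °C to rt
Reagents that add atoms: methyltriphenylphosphonium bromide, C[P+](c1ccccc1)(c1ccccc1)c1ccccc1.[Br-]
Why: Wittig methylenation with the non-stabilised ylide adds the carbon that becomes C1.

Step 4
Reactants: 5 2-methoxy-1-methyl-4-[(2S)-pent-4-en-2-yl]benzene
Product: 7 (4S)-4-(3-methoxy-4-methylphenyl)pentan-1-ol, via B-alkyl-9-borabicyclononane 6 (not isolated)
Conditions: 9-BBN, THF, 0 °C to rt; then aq. NaOH, H2O2, 0 °C
Reagents that add atoms: 9-borabicyclo[3.3.1]nonane, B1C2CCCC1CCC2 (its atoms are carried by 6 only); hydrogen peroxide, OO (supplies the hydroxyl oxygen of 7)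
Why: Brown hydroboration–oxidation, in which 9-BBN adds anti-Markovnikov to the terminal alkene and alkaline peroxide replaces boron by oxygen with retention.

Step 5
Reactants: 7 (4S)-4-(3-methoxy-4-methylphenyl)pentan-1-ol
Product: 8 (4S)-4-(5-methoxy-4-methylcyclohexa-1,4-dien-1-yl)pentan-1-ol
Conditions: Li, liq. NH3, THF, t-BuOH, −78 to −33 °C; MeOH quench
Reagents that add atoms: none
Why: Birch reduction, in which the arene radical anion is protonated at the two unsubstituted para-related carbons (future C7 and C10) so that methoxy, methyl and alkyl all stay on sp2 carbons, giving the C8=C9 enol ether and the C5=C6 alkene; the alcohol is carried as its alkoxide.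

Step 6
Reactants: 8 (4S)-4-(5-methoxy-4-methylcyclohexa-1,4-dien-1-yl)pentan-1-ol
Product: 9 (4S)-4-(5-methoxy-4-methylcyclohexa-1,4-dien-1-yl)pentanal
Conditions: SO3·pyridine, DMSO, i-Pr2NEt, CH2Cl2, 0 °C
Reagents that add atoms: none
Why: Parikh–Doering oxidation (activated DMSO under basic, non-aqueous conditions) should give the aldehyde without exposing the acid-labile enol ether to acid.

Step 7
Reactants: 9 (4S)-4-(5-methoxy-4-methylcyclohexa-1,4-dien-1-yl)pentanal; 10 methyl 2-[bis(2,2,2-trifluoroethoxy)phosphoryl]propanoate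
Product: 11 methyl (2Z,6S)-6-(5-methoxy-4-methylcyclohexa-1,4-dien-1-yl)-2-methylhept-2-enoate
Conditions: KN(SiMe3)2 (KHMDS), 18-crown-6, THF, −78 °C
Reagents that add atoms: none
Why: Still–Gennari olefination, in which the electron-poor bis(trifluoroethyl) phosphonate with a dissociated potassium counter-ion eliminates quickly from the kinetic adduct and so should give the (Z)-trisubstituted enoate C1=C6′ whose geometry later encodes C6′.

Step 8
Reactants: 11 methyl (2Z,6S)-6-(5-methoxy-4-methylcyclohexa-1,4-dien-1-yl)-2-methylhept-2-enoate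
Product: 12 methyl (2S)-2-[(1R,4S,5S)-9-methoxy-4,8-dimethylspiro[4.5]deca-6,8-dien-1-yl]propanoate
Conditions: degassed PhMe (0.01 M), BHT (cat.), base-washed sealed glass tube, 230–250 °C
Reagents that add atoms: none
Why: The step is a concerted, suprafacial six-electron ene reaction in which C5 of the C5=C6 alkene bonds to the enoate β-carbon C1 while a doubly allylic C7–H is passed to the α-carbon C6′ and the alkene moves to C6=C7, in conjugation with the C8=C9 enol ether. The closest known reaction type is the thermal intramolecular type-1 ene cyclisation of 1,6-dienes carrying an ester-activated enophile, which is established for 1-alkenylcyclohexenes giving spiro[4.5]decanes. Ring A closes by 5-exo-trig attack at C1 inside a cis-fused bicyclic transition state, the new carbocycle being fused to the six-membered hydrogen-transfer array. At C5 the C7–H···C6′ hydrogen shuttle forces C6′ onto the C6 side of the new ring, so C6 and the C1 branch are cis; at C1 and C6′ carbon and hydrogen add to the same face of the enoate, so the (Z) geometry (ester cis to C2) becomes the (1R,6′S) pair; the absolute sense of all three follows from the face of C5=C6 that is attacked, which the C4 stereocentre controls. The selectivity needed is attack on the C5 face that leaves the C4 methyl trans to the C1 branch, expected because in that transition state the methyl is pseudo-equatorial on the forming cyclopentane and lies on the C10 side, away from the enoate carbons passing over C6 and C7; the diastereomeric spirocycle is the anticipated minor product and should be separable by chromatography. Dilution, exclusion of oxygen and acid, and a radical inhibitor are meant to suppress dehydrogenation of the 1,4-diene to the anisole, while the quaternary C5 of the product blocks its aromatisation.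

Step 9
Reactants: 12 methyl (2S)-2-[(1R,4S,5S)-9-methoxy-4,8-dimethylspiro[4.5]deca-6,8-dien-1-yl]propanoate
Product: 13 methyl (2S)-2-[(1R,4S,5S)-4,8-dimethyl-9-oxospiro[4.5]dec-7-en-1-yl]propanoate
Conditions: 1 M aq. HCl, THF, 0 °C to rt
Reagents that add atoms: water, O
Why: Acid hydrolysis of the 1-methoxy-1,3-diene (enol ether hydrolysis), in which protonation at the diene terminus C6 and loss of methanol from the hemiacetal give the conjugated 2-methylcyclohexenone, and any double-bond isomer of the dienol ether or β,γ-enone should converge on this thermodynamically favoured enone.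

Step 10
Reactants: 13 methyl (2S)-2-[(1R,4S,5S)-4,8-dimethyl-9-oxospiro[4.5]dec-7-en-1-yl]propanoate
Product: 14 methyl (2S)-2-[(1R,4S,5S,9S)-9-hydroxy-4,8-dimethylspiro[4.5]dec-7-en-1-yl]propanoate
Conditions: (R)-2-methyl-CBS-oxazaborolidine (0.2 equiv), catecholborane, PhMe, −78 °C
Reagents that add atoms: none
Why: Corey–Bakshi–Shibata reduction, in which the ketone binds the oxazaborolidine boron anti to the larger α-methylalkenyl side (C8) and syn to the C10 methylene, so the (R)-catalyst should deliver hydride to the C9 face that gives the (9S) allylic alcohol (oxygen cis to C1 across ring B) under reagent control, 1,2-selectively and without touching the methyl ester.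

Step 11
Reactants: 14 methyl (2S)-2-[(1R,4S,5S,9S)-9-hydroxy-4,8-dimethylspiro[4.5]dec-7-en-1-yl]propanoate
Product: 15 methyl (2S)-2-[(1R,4S,5S,9S)-9-{[tert-butyl(dimethyl)silyl]oxy}-4,8-dimethylspiro[4.5]dec-7-en-1-yl]propanoate
Conditions: TBSCl, imidazole, DMF, rt
Reagents that add atoms: tert-butyldimethylsilyl chloride, CC(C)(C)[Si](C)(C)Cl
Why: Imidazole-promoted silylation of a secondary alcohol masks O9 through the hydride and Lewis-acid steps that follow.

Step 12
Reactants: 15 methyl (2S)-2-[(1R,4S,5S,9S)-9-{[tert-butyl(dimethyl)silyl]oxy}-4,8-dimethylspiro[4.5]dec-7-en-1-yl]propanoate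
Product: 16 (2S)-2-[(1R,4S,5S,9S)-9-{[tert-butyl(dimethyl)silyl]oxy}-4,8-dimethylspiro[4.5]dec-7-en-1-yl]propanal
Conditions: i-Bu2AlH (DIBAL-H), CH2Cl2, −78 °C; MeOH, then aq. potassium sodium tartrate
Reagents that add atoms: none
Why: DIBAL-H half-reduction of the hindered α-branched methyl ester at −78 °C should stop at the aldehyde, and the cold non-basic work-up with immediate use protects the epimerisable C6′ centre.

Step 13
Reactants: 17 3-methylfuran-2(5H)-one
Product: 18 tert-butyl(dimethyl)[(3-methylfuran-2-yl)oxy]silane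
Conditions: TBSOTf, Et3N, CH2Cl2, 0 °C
Reagents that add atoms: tert-butyldimethylsilyl trifluoromethanesulfonate, CC(C)(C)[Si](C)(C)OS(=O)(=O)C(F)(F)F
Why: Soft enolisation and O-silylation of the butenolide give the aromatic 2-silyloxyfuran, the γ-nucleophile for the vinylogous aldol reaction.

Step 14
Reactants: 16 (2S)-2-[(1R,4S,5S,9S)-9-{[tert-butyl(dimethyl)silyl]oxy}-4,8-dimethylspiro[4.5]dec-7-en-1-yl]propanal; 18 tert-butyl(dimethyl)[(3-methylfuran-2-yl)oxy]silane
Product: 19 5-{(2S)-2-[(1R,4S,5S,9S)-9-{[tert-butyl(dimethyl)silyl]oxy}-4,8-dimethylspiro[4.5]dec-7-en-1-yl]-1-hydroxypropyl}-3-methylfuran-2(5H)-one (mixture of diastereomers at the carbinol carbon and at C5 of the lactone)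
Conditions: BF3·OEt2, CH2Cl2, −78 °C; aq. NaHCO3
Reagents that add atoms: none
Why: Vinylogous Mukaiyama aldol reaction, in which the BF3-activated aldehyde is attacked by C5 of the silyloxyfuran (γ-selectivity) to form the C5′–C(lactone) bond; the two new stereocentres do not matter because both are destroyed in the next step.

Step 15
Reactants: 19 5-{(2S)-2-[(1R,4S,5S,9S)-9-{[tert-butyl(dimethyl)silyl]oxy}-4,8-dimethylspiro[4.5]dec-7-en-1-yl]-1-hydroxypropyl}-3-methylfuran-2(5H)-one
Product: 21 (5Z)-5-{(2S)-2-[(1R,4S,5S,9S)-9-{[tert-butyl(dimethyl)silyl]oxy}-4,8-dimethylspiro[4.5]dec-7-en-1-yl]propylidene}-3-methylfuran-2(5H)-one, via secondary mesylate 20 (not isolated)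
Conditions: MsCl, Et3N, CH2Cl2, −20 °C to rt
Reagents that add atoms: methanesulfonyl chloride, CS(=O)(=O)Cl (its atoms are carried by 20 only and leave again in the elimination)
Why: Mesylation followed by base-induced E1cB elimination through the furanolate gives the γ-ylidenebutenolide, and the (Z) isomer (side chain syn to the ring oxygen, away from the ring C4–H) is the thermodynamically preferred product on which both aldol diastereomers should converge.

Step 16
Reactants: 21 (5Z)-5-{(2S)-2-[(1R,4S,5S,9S)-9-{[tert-butyl(dimethyl)silyl]oxy}-4,8-dimethylspiro[4.5]dec-7-en-1-yl]propylidene}-3-methylfuran-2(5H)-one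
Product: 22 (5Z)-5-{(2S)-2-[(1R,4S,5S,9S)-9-hydroxy-4,8-dimethylspiro[4.5]dec-7-en-1-yl]propylidene}-3-methylfuran-2(5H)-one
Conditions: HF·pyridine, pyridine, THF, 0 °C to rt
Reagents that add atoms: none
Why: Fluoride-mediated desilylation under mildly acidic HF·pyridine conditions, chosen over basic Bu4NF to spare the base-sensitive ylidenebutenolide and the C6′ centre.

Step 17
Reactants: 22 (5Z)-5-{(2S)-2-[(1R,4S,5S,9S)-9-hydroxy-4,8-dimethylspiro[4.5]dec-7-en-1-yl]propylidene}-3-methylfuran-2(5H)-one; 23 3-phenylpropanoyl chloride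
Product: 24 (1R,4S,5S,9S)-4,8-dimethyl-1-[(1Z,2S)-1-(4-methyl-5-oxofuran-2(5H)-ylidene)propan-2-yl]spiro[4.5]dec-7-en-9-yl 3-phenylpropanoate (CNP0260277.1)
Conditions: pyridine, DMAP (cat.), CH2Cl2, 0 °C to rt
Reagents that add atoms: none
Why: DMAP-catalysed acylation (nucleophilic catalysis) of the secondary allylic alcohol proceeds with retention at C9 and should deliver the target.

**Compound list**

1 | (3-methoxy-4-methylphenyl)boronic acid | COc1cc(B(O)O)ccc1C | starting material
2 | propan-2-yl (2E)-but-2-enoate | C/C=C/C(=O)OC(C)C | starting material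
3 | propan-2-yl (3S)-3-(3-methoxy-4-methylphenyl)butanoate | CC(C)OC(=O)C[C@H](C)c1ccc(C)c(OC)c1 | intermediate
4 | (3S)-3-(3-methoxy-4-methylphenyl)butanal | O=CC[C@H](C)c1ccc(C)c(OC)c1 | intermediate
5 | 2-methoxy-1-methyl-4-[(2S)-pent-4-en-2-yl]benzene | C=CC[C@H](C)c1ccc(C)c(OC)c1 | intermediate
6 | 9-[(4S)-4-(3-methoxy-4-methylphenyl)pentyl]-9-borabicyclo[3.3.1]nonane | C1CC2CCCC(C1)B2CCC[C@H](C)c1ccc(C)c(OC)c1 | intermediate (not isolated)
7 | (4S)-4-(3-methoxy-4-methylphenyl)pentan-1-ol | OCCC[C@H](C)c1ccc(C)c(OC)c1 | intermediate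
8 | (4S)-4-(5-methoxy-4-methylcyclohexa-1,4-dien-1-yl)pentan-1-ol | OCCC[C@H](C)C1=CCC(C)=C(OC)C1 | intermediate
9 | (4S)-4-(5-methoxy-4-methylcyclohexa-1,4-dien-1-yl)pentanal | O=CCC[C@H](C)C1=CCC(C)=C(OC)C1 | intermediate
10 | methyl 2-[bis(2,2,2-trifluoroethoxy)phosphoryl]propanoate | COC(=O)C(C)P(=O)(OCC(F)(F)F)OCC(F)(F)F | starting material
11 | methyl (2Z,6S)-6-(5-methoxy-4-methylcyclohexa-1,4-dien-1-yl)-2-methylhept-2-enoate | COC(=O)/C(C)=C\CC[C@H](C)C1=CCC(C)=C(OC)C1 | intermediate
12 | methyl (2S)-2-[(1R,4S,5S)-9-methoxy-4,8-dimethylspiro[4.5]deca-6,8-dien-1-yl]propanoate | COC(=O)[C@@H](C)[C@H]2CC[C@H](C)[C@@]23C=CC(C)=C(OC)C3 | intermediate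
13 | methyl (2S)-2-[(1R,4S,5S)-4,8-dimethyl-9-oxospiro[4.5]dec-7-en-1-yl]propanoate | COC(=O)[C@@H](C)[C@H]2CC[C@H](C)[C@@]23CC=C(C)C(=O)C3 | intermediate
14 | methyl (2S)-2-[(1R,4S,5S,9S)-9-hydroxy-4,8-dimethylspiro[4.5]dec-7-en-1-yl]propanoate | COC(=O)[C@@H](C)[C@H]2CC[C@H](C)[C@@]23CC=C(C)[C@@H](O)C3 | intermediate
15 | methyl (2S)-2-[(1R,4S,5S,9S)-9-{[tert-butyl(dimethyl)silyl]oxy}-4,8-dimethylspiro[4.5]dec-7-en-1-yl]propanoate | COC(=O)[C@@H](C)[C@H]2CC[C@H](C)[C@@]23CC=C(C)[C@@H](O[Si](C)(C)C(C)(C)C)C3 | intermediate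
16 | (2S)-2-[(1R,4S,5S,9S)-9-{[tert-butyl(dimethyl)silyl]oxy}-4,8-dimethylspiro[4.5]dec-7-en-1-yl]propanal | O=C[C@@H](C)[C@H]2CC[C@H](C)[C@@]23CC=C(C)[C@@H](O[Si](C)(C)C(C)(C)C)C3 | intermediate
17 | 3-methylfuran-2(5H)-one | CC1=CCOC1=O | starting material
18 | tert-butyl(dimethyl)[(3-methylfuran-2-yl)oxy]silane | Cc1ccoc1O[Si](C)(C)C(C)(C)C | intermediate
19 | 5-{(2S)-2-[(1R,4S,5S,9S)-9-{[tert-butyl(dimethyl)silyl]oxy}-4,8-dimethylspiro[4.5]dec-7-en-1-yl]-1-hydroxypropyl}-3-methylfuran-2(5H)-one (diastereomer mixture at the two new centres) | CC1=CC(OC1=O)C(O)[C@@H](C)[C@H]2CC[C@H](C)[C@@]23CC=C(C)[C@@H](O[Si](C)(C)C(C)(C)C)C3 | intermediate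
20 | methanesulfonate of 19 at the side-chain carbinol | CC1=CC(OC1=O)C(OS(C)(=O)=O)[C@@H](C)[C@H]2CC[C@H](C)[C@@]23CC=C(C)[C@@H](O[Si](C)(C)C(C)(C)C)C3 | intermediate (not isolated)
21 | (5Z)-5-{(2S)-2-[(1R,4S,5S,9S)-9-{[tert-butyl(dimethyl)silyl]oxy}-4,8-dimethylspiro[4.5]dec-7-en-1-yl]propylidene}-3-methylfuran-2(5H)-one | CC1=C/C(=C/[C@@H](C)[C@H]2CC[C@H](C)[C@@]23CC=C(C)[C@@H](O[Si](C)(C)C(C)(C)C)C3)OC1=O | intermediate
22 | (5Z)-5-{(2S)-2-[(1R,4S,5S,9S)-9-hydroxy-4,8-dimethylspiro[4.5]dec-7-en-1-yl]propylidene}-3-methylfuran-2(5H)-one | CC1=C/C(=C/[C@@H](C)[C@H]2CC[C@H](C)[C@@]23CC=C(C)[C@@H](O)C3)OC1=O | intermediate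
23 | 3-phenylpropanoyl chloride | O=C(Cl)CCc1ccccc1 | starting material
24 | (1R,4S,5S,9S)-4,8-dimethyl-1-[(1Z,2S)-1-(4-methyl-5-oxofuran-2(5H)-ylidene)propan-2-yl]spiro[4.5]dec-7-en-9-yl 3-phenylpropanoate | CC1=C/C(=C/[C@@H](C)[C@H]2CC[C@H](C)[C@@]23CC=C(C)[C@@H](OC(=O)CCc2ccccc2)C3)OC1=O | target

**Totals**

Total step count: 17. Longest linear sequence: 16 steps (steps 1–12 and 14–17, from 1 and 2); step 13 is a one-step side branch.

**Steps most likely to fail**

Step 8 (ene spiroannulation). The (Z)-enoate must carry its α-methyl group over ring B, so the cyclisation may be slow enough for dehydrogenation of the 1,4-diene to the anisole to compete, and the C4 centre may discriminate the two faces of C5=C6 only weakly. The fallback sets out from aldehyde 9 and returns at 12. E-selective Wittig olefination with Ph3P=C(CH3)CO2Me would give methyl (2E,6S)-6-(5-methoxy-4-methylcyclohexa-1,4-dien-1-yl)-2-methylhept-2-enoate F1. Its ene cyclisation places the ester, not the methyl group, over ring B and should therefore run at lower temperature, giving methyl (2R)-2-[(1R,4S,5S)-9-methoxy-4,8-dimethylspiro[4.5]deca-6,8-dien-1-yl]propanoate F2, the C6′ epimer. Equilibration through the ester enolate (NaOMe, MeOH), with separation and recycling of the unwanted epimer, would then give 12. In this variant C6′ is set by enolate protonation instead of alkene geometry.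

Step 10 (C9 reduction). Double stereodifferentiation may be mismatched: the spiro ring A may shield the C9 face that the (R)-catalyst has to reach, so that reduction is slow or hydride enters from the C1 side. The fallback sets out from enone 13 and returns at 14. Substrate-controlled Luche reduction (NaBH4, CeCl3·7H2O, MeOH, −78 °C) would give methyl (2S)-2-[(1R,4S,5S,9R)-9-hydroxy-4,8-dimethylspiro[4.5]dec-7-en-1-yl]propanoate F3 when hydride adds from the C1 face. Mitsunobu inversion with 4-nitrobenzoic acid (PPh3, DIAD, THF) would convert it into methyl (2S)-2-[(1R,4S,5S,9S)-4,8-dimethyl-9-[(4-nitrobenzoyl)oxy]spiro[4.5]dec-7-en-1-yl]propanoate F4, and methanolysis (K2CO3, MeOH) would give 14.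

Step 15 (dehydration to the ylidenebutenolide). The C6′–H is vinylogously acidic, since its removal gives a 5-alkenylfuranolate, so the amine base may epimerise C6′ during or after the elimination, and E/Z mixtures may persist. The fallback sets out from aldehyde 16 and returns at 21, bypassing steps 13–15. Ohira–Bestmann homologation (dimethyl (1-diazo-2-oxopropyl)phosphonate, K2CO3, MeOH) would give tert-butyl({(1R,4S,5S,9S)-1-[(2S)-but-3-yn-2-yl]-4,8-dimethylspiro[4.5]dec-7-en-9-yl}oxy)dimethylsilane F5. Sonogashira coupling with (2Z)-3-iodo-2-methylprop-2-enoic acid (Pd(PPh3)4, CuI, Et3N, MeCN) would give (2Z,6S)-6-[(1R,4S,5S,9S)-9-{[tert-butyl(dimethyl)silyl]oxy}-4,8-dimethylspiro[4.5]dec-7-en-1-yl]-2-methylhept-2-en-4-ynoic acid F6, which should lactonise in the same flask by 5-exo-dig anti-addition of the carboxylate to give the (Z)-ylidenebutenolide 21 without an elimination step.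

**Further compounds**

F1 | step 8 | methyl (2E,6S)-6-(5-methoxy-4-methylcyclohexa-1,4-dien-1-yl)-2-methylhept-2-enoate | COC(=O)/C(C)=C/CC[C@H](C)C1=CCC(C)=C(OC)C1
F2 | step 8 | methyl (2R)-2-[(1R,4S,5S)-9-methoxy-4,8-dimethylspiro[4.5]deca-6,8-dien-1-yl]propanoate | COC(=O)[C@H](C)[C@H]2CC[C@H](C)[C@@]23C=CC(C)=C(OC)C3
F3 | step 10 | methyl (2S)-2-[(1R,4S,5S,9R)-9-hydroxy-4,8-dimethylspiro[4.5]dec-7-en-1-yl]propanoate | COC(=O)[C@@H](C)[C@H]2CC[C@H](C)[C@@]23CC=C(C)[C@H](O)C3
F4 | step 10 | methyl (2S)-2-[(1R,4S,5S,9S)-4,8-dimethyl-9-[(4-nitrobenzoyl)oxy]spiro[4.5]dec-7-en-1-yl]propanoate | COC(=O)[C@@H](C)[C@H]2CC[C@H](C)[C@@]23CC=C(C)[C@@H](OC(=O)c4ccc(cc4)[N+](=O)[O-])C3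
F5 | step 15 | tert-butyl({(1R,4S,5S,9S)-1-[(2S)-but-3-yn-2-yl]-4,8-dimethylspiro[4.5]dec-7-en-9-yl}oxy)dimethylsilane | C#C[C@@H](C)[C@H]2CC[C@H](C)[C@@]23CC=C(C)[C@@H](O[Si](C)(C)C(C)(C)C)C3
F6 | step 15 | (2Z,6S)-6-[(1R,4S,5S,9S)-9-{[tert-butyl(dimethyl)silyl]oxy}-4,8-dimethylspiro[4.5]dec-7-en-1-yl]-2-methylhept-2-en-4-ynoic acid | OC(=O)/C(C)=C\C#C[C@@H](C)[C@H]2CC[C@H](C)[C@@]23CC=C(C)[C@@H](O[Si](C)(C)C(C)(C)C)C3
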